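Remark on the chemistry: flavone numbering is used throughout (O1, C2, C3, C4, C4a, C5–C8, C8a; ring B atoms primed); "prenyl" means 3-methylbut-2-enyl and "MOM" means methoxymethyl.

## The problem

Muxiangrine III (15) is a flavone whose ring A is fully substituted (5-OH, 6-CH3, 7-OCH3, 8-CH3) and whose ring B is a catechol carrying a prenyl group at C5', next to the 4'-OH. Rings A and C share the C4a–C8a bond, ring B sits on C2, and the three oxygens on ring A (O1, O5, O7) must end in three different states: ring ether, free phenol and methyl ether. There is no stereocentre, so the task is one of regiochemistry and functional-group compatibility; the only alkene is the prenyl double bond, whose terminus bears two identical methyl groups. A prenyl group ortho to a phenol does not survive strong acid (closure to a 2,2-dimethylchroman) or hydrogenation, the free catechol is easily oxidised and chelates metals, and the pyranone ring is opened by hot hydroxide. The C-methyl groups at C6 and C8 are best brought in with the starting material, because C-methylation of a phloroglucinol-type ring is poorly controlled. The enabling feature is the local symmetry of ring A: C6 and C8 both bear methyl, C7 lies on the axis through C4a, and C5 and C8a both bear oxygen, so C5 and C8a are equivalent as long as ring C is open. A 2,6-dihalogenated aryl ketone can therefore be closed onto either halogen with the same result, and the halogen left over marks C5 for the hydroxyl group.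

## Retrosynthesis

**15 from 14.** The two O–CH2 bonds of the catechol acetal ethers are cut last. MOM ethers are preferred to benzyl ethers (hydrogenolysis would reduce the prenyl alkene) and to aryl silyl ethers (lost in the hydroxide and hydride steps). The precursor 14 has the same skeleton, but its catechol is inert to base, copper and palladium. The forward reaction must be acidic enough to cleave two acetals and mild enough to leave the prenyl group next to the 4'-OH alone.

**14 from 13.** The C5–O bond is traced back to a C5–Br bond. Carrying a protected C5 oxygen through the synthesis instead would destroy the symmetry of ring A before ring closure and would require a regiodefined, unsymmetrical, hexasubstituted arene. Bromoflavone 13 is no smaller than 14, but it is the direct product of the symmetric ring closure. The forward step must hydroxylate a bromide flanked by the C6 methyl group and the peri carbonyl without destroying the pyranone.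

**13 from 12 (key disconnection).** The O1–C8a bond is cut, which opens ring C to the diketone 12. The neighbouring cut, O1–C2 (cyclodehydration of an ortho-hydroxyaryl diketone), would need a 2,6-dioxygenated ketone with the two oxygens already in place, and that leads back to unselective C-methylation chemistry. Cutting O1–C8a keeps ring A as a symmetric dibromide that comes from a cheap acid. Compound 12 is acyclic between two benzene rings and has a mirror-symmetric ring A half. The forward reaction must arylate the enolate oxygen once, at either of two equivalent bromides, and leave the second bromide untouched.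

**12 from 4 and 11.** The C2–C3 bond between the diketone methylene and the ring B carbonyl is cut, giving methyl ketone 4 and ester 11. The opposite polarity (a ring B methyl ketone enolate with acid chloride 3) would place the electrophilic carbon between two ortho bromines, where attack is slow and O-acylation competes. In the chosen sense the nucleophilic carbon of 4 is unhindered and 11 is the only electrophile. The cut is convergent and divides the molecule into two benzene derivatives of similar size. The forward reaction is a crossed Claisen condensation with a single enolisable partner.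

**4 from 2 and 1.** The acyl–methyl bond and the two C–Br bonds are cut. Acid 1 has exactly two free ring positions and both must be brominated, so no regiochemical question exists; each position is ortho to one methyl group and para to the other. The acid 2 is then converted through its chloride 3 to the ketone 4. The forward bromination must avoid ipso attack at the carboxyl-bearing carbon and radical attack on the methyl groups.

**11 from 10, 8, 7, and from 5 and 6.** The aryl–prenyl bond at C5 is traced back to an aromatic Claisen rearrangement of the 1,1-dimethylallyl ether 8, which comes from semihydrogenation of the propargyl ether 7, itself made from ester 5 and chloride 6. Direct C-prenylation of 5 would give mixtures over three ring positions and two oxygens. A cross-coupling would first need a regioselective halogenation and then a prenyl metal with its branched/linear problem. The sigmatropic route places the prenyl group at the only free ortho position of O4. It requires regioselective etherification of the more acidic 4-OH of 5 and a rearrangement that tolerates the neighbouring free hydroxyl.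

## Roads not taken

**Alternative 1:** Ring A would be built last on a finished pyranone by cutting C4a–C5. The precursor A1 is a 2-aryl-4-pyranone with a branched keto ester chain on its other alpha position (future C8a). Base would give an extended enolate running from C8 through C8a to C4a. Attack of C4a on the terminal ester closes the carbocycle, which enolises to the 5,7-dihydroxy-6,8-dimethylflavone A2.

- Merits: the route follows the biosynthetic logic, places both C-methyl groups through the chain, and needs no halogen and no transition metal.
- Weak points: the most acidic proton of A1 lies between the ketone and the ester, so the first enolate formed is a stabilised one that cannot cyclise, and a dianion is needed. The nucleophilic site C4a is a deactivated position of a cross-conjugated pyranone. A1 itself, a polycarbonyl chain on a pyranone, is harder to assemble than 12. A2 still needs selective methylation of the 7-OH, which is flanked by two methyl groups, in the presence of the chelated 5-OH.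
- Comparison: the endgame is as long as the chosen one (methylation plus deprotection against hydroxylation plus deprotection), and it avoids the late hydroxylation. The chosen plan offers in return a precursor made by routine aromatic chemistry and a ring closure of an established reaction class.

**Alternative 2:** Ring C would be formed in one operation from an aryne and an arylpropiolic acid, cutting C8a–O1, C4a–C4 and O1–C2. A fluoride source would unmask the aryne from the silyl triflate A3. The carboxyl group of acid A4 inserts across the aryne, and the resulting ortho-hydroxyaryl ynone closes by conjugate addition to the tris-MOM flavone A5. One acidic step would then give 15.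

- Merits: this is the most convergent of the four plans, with three bonds formed in one flask, and its endgame is one step shorter than the chosen one, with no late hydroxylation.
- Weak points: A3 is a hexasubstituted benzene (silyl, triflate, MOM ether, methyl, methoxy, methyl), and its regiodefined preparation would cost more steps than the whole ring A sequence from 1. The aryne is flanked on both sides, by the MOM ether at C5 and by methyl at C8, so the direction of carboxylate addition depends on the alkoxy group outweighing the methyl group, and the wrong direction gives a regioisomeric flavone that is hard to separate. The ynone intermediate can also close in the five-membered mode to an aurone.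
- Comparison: this plan is better in convergence and endgame length. The chosen plan is better in precursor cost and removes the regiochemical question entirely through the symmetry of 12.

**Alternative 3:** Ring A would be grown on a pyranone by a vinylketene benzannulation. Irradiation of the pyranonyl diazo ketone A6 would trigger a Wolff shift (forming C8–C8a) to a methyl(pyranonyl)ketene. The ketene adds the ynol ether A7 (C5–C6 and C7–C8), and the cyclobutenone opens and closes by six-electron electrocyclisation (C4a–C5) to the phenol A8, which is the same compound as 14.

- Merits: the intrinsic regiochemistry of ketene–ynol ether cycloaddition places 5-OH, 6-CH3, 7-OCH3 and 8-CH3 correctly in one step, with no halogen and no hydroxylation. If it worked, it would reach 14 with at least the same economy and more elegance than the chosen plan.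
- Weak points: A6 must be made from a 6-aryl-4-oxopyran-2-carboxylic acid derivative that already carries the prenylated ring B, followed by diazo installation. The 4-pyranone chromophore is itself photoreactive at the wavelengths used for the diazo ketone. The alkene that must act as the vinyl part (C4a=C8a) belongs to an electron-poor, cross-conjugated ring. A7 is a volatile, sensitive reagent needed in excess, and the ketene can also add to the prenyl alkene of a second molecule.
- Comparison: this plan is better in directness. The chosen plan is better in reliability: thermal, well-precedented reactions, a key step from a known class, and three cheap aromatic starting materials.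

Key step: step 8

## Route

Step 1
Reactants: 1 4-methoxy-3,5-dimethylbenzoic acid
Product: 2 2,6-dibromo-4-methoxy-3,5-dimethylbenzoic acid
Conditions: NBS (2.3 equiv), CF3CO2H, H2SO4 (1 equiv), 25–40 °C, dark
Reagents that add atoms: N-bromosuccinimide, O=C1CCC(=O)N1Br
Why: Electrophilic aromatic bromination; C2 and C6 are the only free ring positions and each is ortho to one methyl group and para to the other, so acid-activated NBS should brominate both in turn despite the adjacent carboxyl group. The strongly acidic, dark medium keeps the carboxyl group protonated (no ipso bromodecarboxylation) and suppresses radical bromination of the methyl groups.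

Step 2
Reactants: 2 2,6-dibromo-4-methoxy-3,5-dimethylbenzoic acid
Product: 4 1-(2,6-dibromo-4-methoxy-3,5-dimethylphenyl)ethan-1-one, via acid chloride 3 (not isolated)
Conditions: (COCl)2, DMF (cat.), CH2Cl2, 0 to 25 °C; evaporate; MeMgBr (1.1 equiv), CuI (5 mol %), THF, −40 to 0 °C
Reagents that add atoms: methylmagnesium bromide, C[Mg]Br; oxalyl chloride, ClC(=O)C(=O)Cl (supplies only the chlorine of intermediate 3)
Why: DMF-catalysed acid chloride formation followed by copper-catalysed acylation of a Grignard reagent. The ketone 4 is shielded by two ortho bromines and twisted out of the ring plane, so it should not add a second methyl group, and MeMgBr does not exchange with aryl bromides at this temperature.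

Step 3
Reactants: 5 methyl 3,4-dihydroxybenzoate; 6 3-chloro-3-methylbut-1-yne
Product: 7 methyl 3-hydroxy-4-[(2-methylbut-3-yn-2-yl)oxy]benzoate
Conditions: K2CO3 (1.05 equiv), KI (0.1 equiv), CuI (5 mol %), acetone, 50 °C, Ar
Reagents that add atoms: none
Why: Copper-assisted O-alkylation of a phenoxide with a tertiary propargylic chloride. The 4-OH, para to the ester, is the more acidic hydroxyl, so one equivalent of carbonate should direct the ether to O4 and leave the 3-OH free.

Step 4
Reactants: 7 methyl 3-hydroxy-4-[(2-methylbut-3-yn-2-yl)oxy]benzoate
Product: 8 methyl 3-hydroxy-4-[(2-methylbut-3-en-2-yl)oxy]benzoate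
Conditions: H2 (1 atm), Pd/CaCO3 poisoned with Pb(OAc)2 (Lindlar catalyst), quinoline, EtOAc, 25 °C
Reagents that add atoms: none
Why: Lindlar semihydrogenation of the terminal alkyne to the terminal alkene; quinoline and control of hydrogen uptake prevent over-reduction, and the ester and phenol are inert.

Step 5
Reactants: 8 methyl 3-hydroxy-4-[(2-methylbut-3-en-2-yl)oxy]benzoate
Product: 10 methyl 3,4-dihydroxy-5-(3-methylbut-2-enyl)benzoate, via cyclohexadienone 9 (not isolated)
Conditions: PhNEt2, 130 °C, Ar
Reagents that add atoms: none
Why: Aromatic Claisen rearrangement; the [3,3] shift delivers the allyl terminus to C5, the only free ortho position of O4, with allylic transposition to the 3-methylbut-2-enyl group, and dienone 9 enolises to the catechol. The tertiary allyl ether rearranges at moderate temperature, and the amine solvent buffers against acid-catalysed chroman formation.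

Step 6
Reactants: 10 methyl 3,4-dihydroxy-5-(3-methylbut-2-enyl)benzoate
Product: 11 methyl 3,4-bis(methoxymethoxy)-5-(3-methylbut-2-enyl)benzoate
Conditions: MOMCl (3 equiv), iPr2NEt (4 equiv), CH2Cl2, 0 to 25 °C
Reagents that add atoms: chloromethyl methyl ether, COCCl
Why: Standard alkylation of both phenols to MOM ethers, which withstand the hydride, carbonate and hydroxide bases of steps 7 to 9 and are removed by mild acid.

Step 7
Reactants: 4 1-(2,6-dibromo-4-methoxy-3,5-dimethylphenyl)ethan-1-one; 11 methyl 3,4-bis(methoxymethoxy)-5-(3-methylbut-2-enyl)benzoate
Product: 12 1-(2,6-dibromo-4-methoxy-3,5-dimethylphenyl)-3-[3,4-bis(methoxymethoxy)-5-(3-methylbut-2-enyl)phenyl]propane-1,3-dione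
Conditions: NaH (3 equiv), THF, 0 to 66 °C; then AcOH, 0 °C
Reagents that add atoms: none
Why: Crossed Claisen condensation; 4 is the only enolisable partner and its self-aldol is blocked by the two ortho bromines, so its sodium enolate should acylate on carbon with ester 11, driven by formation of the stabilised diketonate. Any premature ring closure of the diketonate would only give 13.

Step 8
Reactants: 12 1-(2,6-dibromo-4-methoxy-3,5-dimethylphenyl)-3-[3,4-bis(methoxymethoxy)-5-(3-methylbut-2-enyl)phenyl]propane-1,3-dione
Product: 13 5-bromo-7-methoxy-6,8-dimethyl-2-[3,4-bis(methoxymethoxy)-5-(3-methylbut-2-enyl)phenyl]-4H-chromen-4-one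
Conditions: CuI (10 mol %), N,N'-dimethylethylenediamine (20 mol %), K2CO3 (2 equiv), DMF (0.02 M), 90 °C, Ar
Reagents that add atoms: none
Why: K2CO3 converts the 1,3-diketone into its potassium enolate, whose oxygen on the ring B side (the future O1) binds diamine-ligated monovalent copper. Oxidative addition into one ortho C–Br bond gives an aryl trivalent copper enolate that forms O1–C8a by C–O reductive elimination; with the ortho carbonyl as activating group an addition–elimination pathway at the same carbon may contribute. The closest known reaction type is the CuI-catalysed intramolecular Ullmann O-arylation of 1-(2-bromoaryl)-1,3-diketones to flavones. Ring C closes as a six-membered ring by attack of the enolate oxygen on the ipso carbon C8a, formally 6-exo-trig with respect to the departing bromide. No stereocentre is formed. Oxygen arylation is required and is the only possibility, because bonding of C3 or of the other enolate oxygen to C8a would give a four-membered ring. Selectivity between the two bromides is not needed, since they are exchanged by the mirror plane through C4a and C7 of ring A and either closure gives 13. The second bromide is retained because after closure no nucleophile is within its reach, and dilution disfavours intermolecular coupling.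

Step 9
Reactants: 13 5-bromo-7-methoxy-6,8-dimethyl-2-[3,4-bis(methoxymethoxy)-5-(3-methylbut-2-enyl)phenyl]-4H-chromen-4-one
Product: 14 5-hydroxy-7-methoxy-6,8-dimethyl-2-[3,4-bis(methoxymethoxy)-5-(3-methylbut-2-enyl)phenyl]-4H-chromen-4-one
Conditions: Pd2(dba)3 (2 mol %), tBuXPhos (8 mol %), KOH (3 equiv), 1,4-dioxane/H2O 1:1, 90 °C, Ar; then AcOH to pH 5
Reagents that add atoms: potassium hydroxide, [K+].[OH-]
Why: Palladium-catalysed hydroxylation of an aryl bromide (Buchwald type): oxidative addition of zerovalent palladium into the C5–Br bond, exchange of bromide for hydroxide, and C–O reductive elimination promoted by the bulky biarylphosphine. If hydroxide opens the pyranone reversibly, the opened diketone has equivalent oxygens at C5 and C8a, so acidification can only close back to 14. The MOM ethers, the aryl methyl ether and the prenyl group are stable to aqueous base.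

Step 10
Reactants: 14 5-hydroxy-7-methoxy-6,8-dimethyl-2-[3,4-bis(methoxymethoxy)-5-(3-methylbut-2-enyl)phenyl]-4H-chromen-4-one
Product: 15 2-[3,4-dihydroxy-5-(3-methylbut-2-enyl)phenyl]-5-hydroxy-7-methoxy-6,8-dimethyl-4H-chromen-4-one (muxiangrine III)
Conditions: HCl (3 M aq.), MeOH, 40 °C
Reagents that add atoms: none
Why: Acid-catalysed acetal exchange with methanol removes both MOM groups. The conditions are kept mild and short so that the 4'-OH does not add to the neighbouring prenyl double bond (chroman formation), and the aryl methyl ether at C7 is not touched.

## Compound list

1 | 4-methoxy-3,5-dimethylbenzoic acid | COc1c(C)cc(cc1C)C(=O)O | starting material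
2 | 2,6-dibromo-4-methoxy-3,5-dimethylbenzoic acid | COc1c(C)c(Br)c(C(=O)O)c(Br)c1C | intermediate
3 | 2,6-dibromo-4-methoxy-3,5-dimethylbenzoyl chloride (formed in the flask, not isolated) | COc1c(C)c(Br)c(C(=O)Cl)c(Br)c1C | intermediate
4 | 1-(2,6-dibromo-4-methoxy-3,5-dimethylphenyl)ethan-1-one | COc1c(C)c(Br)c(C(C)=O)c(Br)c1C | intermediate
5 | methyl 3,4-dihydroxybenzoate | COC(=O)c1ccc(O)c(O)c1 | starting material
6 | 3-chloro-3-methylbut-1-yne | CC(C)(Cl)C#C | starting material
7 | methyl 3-hydroxy-4-[(2-methylbut-3-yn-2-yl)oxy]benzoate | COC(=O)c1ccc(OC(C)(C)C#C)c(O)c1 | intermediate
8 | methyl 3-hydroxy-4-[(2-methylbut-3-en-2-yl)oxy]benzoate | COC(=O)c1ccc(OC(C)(C)C=C)c(O)c1 | intermediate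
9 | methyl 5-hydroxy-3-(3-methylbut-2-enyl)-4-oxocyclohexa-1,5-diene-1-carboxylate (racemic, formed in the flask, not isolated; its centre is lost on enolisation) | COC(=O)C1=CC(CC=C(C)C)C(=O)C(O)=C1 | intermediate
10 | methyl 3,4-dihydroxy-5-(3-methylbut-2-enyl)benzoate | COC(=O)c1cc(O)c(O)c(CC=C(C)C)c1 | intermediate
11 | methyl 3,4-bis(methoxymethoxy)-5-(3-methylbut-2-enyl)benzoate | COC(=O)c1cc(OCOC)c(OCOC)c(CC=C(C)C)c1 | intermediate
12 | 1-(2,6-dibromo-4-methoxy-3,5-dimethylphenyl)-3-[3,4-bis(methoxymethoxy)-5-(3-methylbut-2-enyl)phenyl]propane-1,3-dione | COc1c(C)c(Br)c(C(=O)CC(=O)c2cc(OCOC)c(OCOC)c(CC=C(C)C)c2)c(Br)c1C | intermediate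
13 | 5-bromo-7-methoxy-6,8-dimethyl-2-[3,4-bis(methoxymethoxy)-5-(3-methylbut-2-enyl)phenyl]-4H-chromen-4-one | COc1c(C)c(Br)c2c(=O)cc(-c3cc(OCOC)c(OCOC)c(CC=C(C)C)c3)oc2c1C | intermediate
14 | 5-hydroxy-7-methoxy-6,8-dimethyl-2-[3,4-bis(methoxymethoxy)-5-(3-methylbut-2-enyl)phenyl]-4H-chromen-4-one | COc1c(C)c(O)c2c(=O)cc(-c3cc(OCOC)c(OCOC)c(CC=C(C)C)c3)oc2c1C | intermediate
15 | 2-[3,4-dihydroxy-5-(3-methylbut-2-enyl)phenyl]-5-hydroxy-7-methoxy-6,8-dimethyl-4H-chromen-4-one (muxiangrine III) | COc1c(C)c(O)c2c(=O)cc(-c3cc(O)c(O)c(CC=C(C)C)c3)oc2c1C | target

## Step count and risks

Total: 10 steps. Longest linear sequence: 8 steps (from 5 and 6 through steps 3, 4, 5, 6, 7, 8, 9 and 10); the ring A branch (steps 1 and 2) joins at step 7.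

**Step 8 (key step).** Most likely failure: slow oxidative addition at a C–Br bond flanked by a methyl group and the acyl substituent, made worse by the diketonate binding copper as an unreactive chelate. Forcing conditions would then lead to retro-Claisen cleavage of the diketone or reductive loss of bromine. Fallback, setting out from 4 and rejoining at 15: both bromides of 4 are replaced by hydroxyl under palladium catalysis (Pd2(dba)3, tBuXPhos, KOH, dioxane/water), which is unproblematic on a ketone without a base-sensitive ring, to give 1-(2,6-dihydroxy-4-methoxy-3,5-dimethylphenyl)ethan-1-one F1. Its lithium polyanion (LiN(SiMe3)2, THF) is acylated with ester 11 to the diketone 1-(2,6-dihydroxy-4-methoxy-3,5-dimethylphenyl)-3-[3,4-bis(methoxymethoxy)-5-(3-methylbut-2-enyl)phenyl]propane-1,3-dione F2. Warming F2 in methanolic HCl closes ring C by cyclodehydration (O1–C2 instead of O1–C8a) and removes the MOM groups in the same operation, giving 15. The symmetry of ring A again allows only one flavone.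

**Step 9.** Most likely failure: loss of material through hydroxide opening of the pyranone followed by retro-Claisen cleavage, or sluggish C–O reductive elimination at the doubly ortho-substituted carbon with protodebromination. Fallback, setting out from 13 and rejoining at 14: Miyaura borylation (Pd(dppf)Cl2, B2pin2, KOAc, dioxane, 90 °C) replaces hydroxide by acetate as the base and should give 7-methoxy-6,8-dimethyl-2-[3,4-bis(methoxymethoxy)-5-(3-methylbut-2-enyl)phenyl]-5-(4,4,5,5-tetramethyl-1,3,2-dioxaborolan-2-yl)-4H-chromen-4-one F3. Oxidation of the C–B bond with NaBO3·4H2O in THF/water, which spares the prenyl alkene and the pyranone, gives 14.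

**Step 1.** Most likely failure: ipso attack at the carboxyl-bearing carbon (para to the methoxy group) with loss of the carboxyl group, an incomplete second bromination, or radical bromination of a methyl group. Fallback, setting out from 1 and rejoining at 2: the acid is first converted (MeI, K2CO3, DMF) to methyl 4-methoxy-3,5-dimethylbenzoate F4, which cannot decarboxylate. Bromination (Br2, Fe powder, CH2Cl2, or NBS in H2SO4) gives methyl 2,6-dibromo-4-methoxy-3,5-dimethylbenzoate F5. Because its carbonyl is too hindered for saponification, the ester methyl is removed by nucleophilic displacement at carbon with LiI in hot pyridine, giving 2.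

**Step 5.** Most likely failure: fragmentation of the tertiary allyl ether back to the phenol, or follow-up cyclisation of the ortho-prenyl catechol at the rearrangement temperature; both are favoured by the free neighbouring hydroxyl. Fallback, setting out from 8 and rejoining at 11: the 3-OH is protected first (MOMCl, iPr2NEt) to methyl 3-(methoxymethoxy)-4-[(2-methylbut-3-en-2-yl)oxy]benzoate F6. The Claisen rearrangement of F6, thermally or with Eu(fod)3 catalysis at lower temperature, gives methyl 4-hydroxy-3-(methoxymethoxy)-5-(3-methylbut-2-enyl)benzoate F7, and a second MOM protection gives 11.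

**Step 7.** Most likely failure: sluggish attack of the hindered enolate on the electron-rich, weakly electrophilic ester, with decomposition on prolonged heating. Fallback, setting out from 11 and rejoining at 12: saponification (LiOH, THF/MeOH/water) gives 3,4-bis(methoxymethoxy)-5-(3-methylbut-2-enyl)benzoic acid F8. Activation with 1,1'-carbonyldiimidazole gives the acyl imidazole [3,4-bis(methoxymethoxy)-5-(3-methylbut-2-enyl)phenyl](1H-imidazol-1-yl)methanone F9, which acylates the preformed lithium enolate of 4 (LiN(SiMe3)2, THF, −78 °C to 25 °C) to give 12.

## Further compounds

F1 | step 8 | 1-(2,6-dihydroxy-4-methoxy-3,5-dimethylphenyl)ethan-1-one | COc1c(C)c(O)c(C(C)=O)c(O)c1C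
F2 | step 8 | 1-(2,6-dihydroxy-4-methoxy-3,5-dimethylphenyl)-3-[3,4-bis(methoxymethoxy)-5-(3-methylbut-2-enyl)phenyl]propane-1,3-dione | COc1c(C)c(O)c(C(=O)CC(=O)c2cc(OCOC)c(OCOC)c(CC=C(C)C)c2)c(O)c1C
F3 | step 9 | 7-methoxy-6,8-dimethyl-2-[3,4-bis(methoxymethoxy)-5-(3-methylbut-2-enyl)phenyl]-5-(4,4,5,5-tetramethyl-1,3,2-dioxaborolan-2-yl)-4H-chromen-4-one | COc1c(C)c(B2OC(C)(C)C(C)(C)O2)c2c(=O)cc(-c3cc(OCOC)c(OCOC)c(CC=C(C)C)c3)oc2c1C
F4 | step 1 | methyl 4-methoxy-3,5-dimethylbenzoate | COC(=O)c1cc(C)c(OC)c(C)c1
F5 | step 1 | methyl 2,6-dibromo-4-methoxy-3,5-dimethylbenzoate | COC(=O)c1c(Br)c(C)c(OC)c(C)c1Br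
F6 | step 5 | methyl 3-(methoxymethoxy)-4-[(2-methylbut-3-en-2-yl)oxy]benzoate | COCOc1cc(C(=O)OC)ccc1OC(C)(C)C=C
F7 | step 5 | methyl 4-hydroxy-3-(methoxymethoxy)-5-(3-methylbut-2-enyl)benzoate | COCOc1cc(C(=O)OC)cc(CC=C(C)C)c1O
F8 | step 7 | 3,4-bis(methoxymethoxy)-5-(3-methylbut-2-enyl)benzoic acid | OC(=O)c1cc(OCOC)c(OCOC)c(CC=C(C)C)c1
F9 | step 7 | [3,4-bis(methoxymethoxy)-5-(3-methylbut-2-enyl)phenyl](1H-imidazol-1-yl)methanone | O=C(c1cc(OCOC)c(OCOC)c(CC=C(C)C)c1)n1ccnc1
A1 | alternative 1 | methyl 4-{6-[3,4-bis(methoxymethoxy)-5-(3-methylbut-2-enyl)phenyl]-4-oxo-4H-pyran-2-yl}-2-methyl-3-oxopentanoate (mixture of stereoisomers, both centres lost on aromatisation) | COC(=O)C(C)C(=O)C(C)c1cc(=O)cc(-c2cc(OCOC)c(OCOC)c(CC=C(C)C)c2)o1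
A2 | alternative 1 | 5,7-dihydroxy-6,8-dimethyl-2-[3,4-bis(methoxymethoxy)-5-(3-methylbut-2-enyl)phenyl]-4H-chromen-4-one | Cc1c(O)c(C)c2oc(-c3cc(OCOC)c(OCOC)c(CC=C(C)C)c3)cc(=O)c2c1O
A3 | alternative 2 | 5-methoxy-3-(methoxymethoxy)-4,6-dimethyl-2-(trimethylsilyl)phenyl trifluoromethanesulfonate | COCOc1c(C)c(OC)c(C)c(OS(=O)(=O)C(F)(F)F)c1[Si](C)(C)C
A4 | alternative 2 | 3-[3,4-bis(methoxymethoxy)-5-(3-methylbut-2-enyl)phenyl]prop-2-ynoic acid | OC(=O)C#Cc1cc(OCOC)c(OCOC)c(CC=C(C)C)c1
A5 | alternative 2 | 7-methoxy-5-(methoxymethoxy)-6,8-dimethyl-2-[3,4-bis(methoxymethoxy)-5-(3-methylbut-2-enyl)phenyl]-4H-chromen-4-one | COCOc1c(C)c(OC)c(C)c2oc(-c3cc(OCOC)c(OCOC)c(CC=C(C)C)c3)cc(=O)c12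
A6 | alternative 3 | 2-[3,4-bis(methoxymethoxy)-5-(3-methylbut-2-enyl)phenyl]-6-(2-diazopropanoyl)-4H-pyran-4-one | CC(=[N+]=[N-])C(=O)c1cc(=O)cc(-c2cc(OCOC)c(OCOC)c(CC=C(C)C)c2)o1
A7 | alternative 3 | 1-methoxyprop-1-yne | COC#CC
A8 | alternative 3 | 5-hydroxy-7-methoxy-6,8-dimethyl-2-[3,4-bis(methoxymethoxy)-5-(3-methylbut-2-enyl)phenyl]-4H-chromen-4-one (same structure as 14) | COc1c(C)c(O)c2c(=O)cc(-c3cc(OCOC)c(OCOC)c(CC=C(C)C)c3)oc2c1C
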